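The target forms in the first phase, where two steps can destroy it. While it sits in the second phase, neither step touches it, so you want the share that gets across.

starting material 0.50 M; reagent in the second phase 0.900 equiv; time 1.0 h; volume of the second phase over the first 1.0

    reagent in the reaction phase ⇌ reagent in the second phase, rate k1*([reagent in the reaction phase] - [reagent in the second phase]/K1) per volume of the first phase (K1 = 1.3, k1 = 0.11 min⁻¹)
    starting material + reagent in the reaction phase → target (k2 = 3.5 M⁻¹ min⁻¹)
    target ⇌ product in the second phase, rate k3*([target] - [product in the second phase]/K3) per volume of the first phase (K3 = 27, k3 = 0.17 min⁻¹)
    target → decomposed product (k4 = 0.062 min⁻¹)
    starting material + target → side product (k5 = 0.21 M⁻¹ min⁻¹)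

- percent here means starting material units held: one side product counts as two
- what is said of target includes product in the second phase
- in the second phase: reagent in the second phase, product in the second phase; everything else is in the first
- charges count per volume of the first phase; a concentration in a rate is the amount of a species over the volume of its own phase; every rate counts per litre of the first phase
- run time (flask): 1.0 h

1. target and product in the second phase together at 1.0 h, in percent of the starting material charged
2. the change that raises the amount of target and product in the second phase together at 1.0 h, in percent of the starting material charged most ("none" if none brings more than 2 percentage points) (theta / epsilon / zeta / none)
3. amount of target and product in the second phase together at 1.0 h, in percent of the starting material charged, after zeta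

Here is my ladder of half-lives, fastest first, with starting material as charged:

| Event | Half-life |
|---|---|
| reagent in the reaction phase reacts | 0.40 min |
| target is extracted | 4.08 min |
| target goes to side product | 6.60 min |
| reagent crosses from the second phase | 8.19 min |
| target decomposes | 11.2 min |

With starting material as charged, reagent in the reaction phase is consumed much faster than reagent crosses, so at that stage c(reagent in the reaction phase) stays small and crossing is the rate-limiting step for making target. Target in the first phase, all exits together, has a half-life of 2.06 min, shorter than that of the crossing, so each new target is split soon after it forms.

Freeze c(starting material) at half its charge, neglect back-flow, and extraction takes 59.8%. This is the capture share: the extraction coefficient over itself plus the decomposition constant plus the side-path constant times c(starting material). The run outlasts the half-life of the crossing, so I count the reagent as turned over. Its charge allows 90.0% of target, and I commit to 53.8%.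

The forecast gives 50%, lower than my figure, and 56% after doubling the reagent. It picks epsilon, saying “faster extraction cuts both losses”.

The flask gives 49.1%, and 54.8% after doubling the reagent; epsilon is best, at 10 percentage points. At 1.00 h the second phase holds 47.3% against 22.1% decomposed product and 26.0% side product, each side product having consumed one target, a capture share read as 57.4%. Doubling the extraction coefficient lifts the reckoned share to 74.8%, which scales the yield up by 12 points.

For the neighbour charged with 2.0 M of starting material, same equivalents and time, the capture share falls to 38.5%, giving 34.7%. That flask holds 32.5%, with 52.5% as side product.

Its constants belong to no real substance, and the outcome is calculated.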